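The arene is joined late, through C11, to a bicyclic aldehyde (C9–CHO), and the C9=C11 double bond follows by dehydration. Everything rests on building the trans-decalin from an acyclic geranyl β-keto ester: a chiral Brønsted acid protonates the terminal alkene and, in one operation, closes ring A by the C4–C5 bond and ring B by the C9–C10 bond, setting C5 and C10. The step exploits the gem-dimethyl carbon C4 next to the ring-fusion C5–H that is trans to the C10 methyl, the imprint of a chair–chair cation–olefin cascade. The precursor is methyl (6E)-7,11-dimethyl-3-oxododeca-6,10-dienoate; its ketone later becomes the C8 methyl stereocentre.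

Key step: step 2

Remark on numbering: the decalin carries drimane numbers (C4 gem-dimethyl, C5 and C10 ring fusion, C8 methyl-bearing carbon, C9 alkene carbon, C11 benzylic CH). The arene is numbered C1′ (bonded to C11), C2′ (O-sulfate), C3′ (CHO), C4′ (OH), C5′ (O-sulfate), C6′ (H).

Remark on the catalyst: IDPi means a confined imidodiphosphorimidate Brønsted acid, two 3,3′-diaryl-BINOL phosphorus units joined through nitrogen, each phosphorus carrying an =N–SO2CF3 group.

Assumption: the sulfate half-esters 22 and 23 are written in the neutral hydrogen sulfate form of the target SMILES. In practice 22 would be handled as its sodium salt and 23 set free on an H+ exchange resin, kept cold.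

Step 1
Reactants: 1 methyl acetoacetate; 2 geranyl bromide
Product: 4 methyl (6E)-7,11-dimethyl-3-oxododeca-6,10-dienoate, via acetoacetate dianion 3 (not isolated)
Conditions: NaH, THF, 0 °C; n-BuLi, 0 °C; 2, 0 °C → rt; aq. HCl
Reagents that add atoms: none
Why: Dianion γ-alkylation of a β-keto ester, in which the more basic terminal carbanion of 3 displaces the primary allylic bromide by SN2 with the E alkene retained.

Step 2
Reactants: 4 methyl (6E)-7,11-dimethyl-3-oxododeca-6,10-dienoate
Product: 5 methyl (1R,4aS,8aS)-5,5,8a-trimethyl-2-oxodecahydronaphthalene-1-carboxylate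
Conditions: chiral IDPi Brønsted acid (5 mol %), (CF3)3COH, −20 °C
Reagents that add atoms: none
Why: Proposed new method: the confined chiral acid protonates C3 of the terminal trisubstituted alkene of 4 while its counter-anion is hydrogen-bonded to the enolised β-keto ester, and in a chair–chair array the developing C4 cation is taken up by C5 of the (E)-C5=C10 alkene (ring A, 6-endo-trig, new C4–C5 bond) and the C10 cation by the enol carbon C9 (ring B, 6-endo-trig, new C9–C10 bond). The closest known reaction types are the catalytic asymmetric IDPi-promoted proton-initiated bicyclization of hydroxyl- or carboxyl-terminated polyenes and the SnCl4-promoted racemic bicyclization of polyene β-keto esters of exactly this kind; new is their combination, an enol terminator under chiral Brønsted acid control. C5 and C10 are set together: the E geometry of the C5=C10 alkene and anti addition across it give the trans ring fusion (5α-H, 10β-CH3), the catalyst pocket selects the alkene face, and the catalyst antipode that leads to the (4aS,8aS) series is used. C9 should end with the ester equatorial (1R) by keto–enol equilibration, and this centre is removed later in any case. The step needs initiation at the terminal and not the internal alkene (only terminal protonation is assisted by concerted C4–C5 bonding in the folded substrate) and C- over O-capture of the C10 cation (an enol ether from O-capture should re-ionise under the acid and funnel to the β-keto ester).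

Step 3
Reactants: 5 methyl (1R,4aS,8aS)-5,5,8a-trimethyl-2-oxodecahydronaphthalene-1-carboxylate
Product: 6 methyl (1S,4aS,8aS)-5,5,8a-trimethyl-2-methylidenedecahydronaphthalene-1-carboxylate
Conditions: Ph3PCH3Br, NaN(SiMe3)2, toluene, 0 → 80 °C
Reagents that add atoms: methyltriphenylphosphonium bromide, C[P+](c1ccccc1)(c1ccccc1)c1ccccc1.[Br-]
Why: Wittig methylenation of the C8 ketone with the non-stabilised ylide in excess (part of it is tied up reversibly by the acidic C9–H), which should give the exocyclic C8=C12 alkene without touching the ester and creates no stereocentre.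

Step 4
Reactants: 6 methyl (1S,4aS,8aS)-5,5,8a-trimethyl-2-methylidenedecahydronaphthalene-1-carboxylate
Product: 7 methyl (1S,2S,4aS,8aS)-2,5,5,8a-tetramethyldecahydronaphthalene-1-carboxylate
Conditions: H2 (1 atm), PtO2, EtOAc, rt
Reagents that add atoms: none
Why: Heterogeneous catalytic hydrogenation, in which the catalyst surface should approach the exocyclic alkene from the α face, away from the axial C10 methyl and the β C9 ester, so that hydrogen adds to C8 from below and the new methyl is β (axial, 8S in drimane numbering).

Step 5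
Reactants: 7 methyl (1S,2S,4aS,8aS)-2,5,5,8a-tetramethyldecahydronaphthalene-1-carboxylate
Product: 8 (1S,2S,4aS,8aS)-2,5,5,8a-tetramethyldecahydronaphthalene-1-carbaldehyde
Conditions: i-Bu2AlH, toluene, −78 °C; aq. Rochelle salt
Reagents that add atoms: none
Why: Partial reduction of an ester with i-Bu2AlH, where the hindered tetrahedral aluminium hemiacetal should persist at −78 °C and release the aldehyde only on work-up; C8 cannot epimerise and the C9 centre is destroyed later.

Step 6
Reactants: 9 2,5-dihydroxybenzaldehyde
Product: 10 2,5-bis(methoxymethoxy)benzaldehyde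
Conditions: MOMCl, i-Pr2NEt, CH2Cl2, 0 °C → rt
Reagents that add atoms: chloromethyl methyl ether, COCCl
Why: Williamson-type O-alkylation of both phenols to MOM ethers, the group that later stabilises the ortho-aryllithium and is removed by mild acid.

Step 7
Reactants: 10 2,5-bis(methoxymethoxy)benzaldehyde
Product: 12 2,5-bis(methoxymethoxy)phenol, via aryl formate 11 (not isolated)
Conditions: mCPBA, NaHCO3, CH2Cl2, 0 °C → rt; K2CO3, MeOH, rt
Reagents that add atoms: 3-chloroperbenzoic acid, OOC(=O)c1cccc(Cl)c1
Why: Dakin-type Baeyer–Villiger oxidation, in which the electron-rich aryl group migrates to oxygen to give formate 11 and methanolysis then frees the phenol, so the formyl carbon is replaced by the unique hydroxyl that becomes the C4′ oxygen.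

Step 8
Reactants: 12 2,5-bis(methoxymethoxy)phenol
Product: 13 2-hydroxy-3,6-bis(methoxymethoxy)benzaldehyde
Conditions: MgCl2, Et3N, (CH2O)n, MeCN, 80 °C
Reagents that add atoms: paraformaldehyde (formaldehyde), C=O
Why: Magnesium-mediated ortho-formylation of a phenol (Casnati–Skattebøl), in which the magnesium phenoxide delivers formaldehyde only ortho to the hydroxyl and, one ortho position being occupied by OMOM, the formyl group can enter only between OH and the other OMOM group (the future C3′).

Step 9
Reactants: 13 2-hydroxy-3,6-bis(methoxymethoxy)benzaldehyde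
Product: 14 5-bromo-2-hydroxy-3,6-bis(methoxymethoxy)benzaldehyde
Conditions: NBS, MeCN, 0 °C
Reagents that add atoms: N-bromosuccinimide, BrN1C(=O)CCC1=O
Why: Electrophilic aromatic bromination directed para to the free hydroxyl (both of its ortho positions are occupied), a position that is also ortho to an OMOM group and meta to the aldehyde, whereas the only other free position is para to the aldehyde.

Step 10
Reactants: 14 5-bromo-2-hydroxy-3,6-bis(methoxymethoxy)benzaldehyde
Product: 15 2-(allyloxy)-5-bromo-3,6-bis(methoxymethoxy)benzaldehyde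
Conditions: allyl bromide, K2CO3, DMF, 50 °C
Reagents that add atoms: allyl bromide, C=CCBr
Why: Williamson ether synthesis capping the remaining phenol as an allyl ether, which should survive butyllithium at −78 °C, acid and sulfation and can be removed at the end with zerovalent palladium without harm to aryl sulfates.

Step 11
Reactants: 15 2-(allyloxy)-5-bromo-3,6-bis(methoxymethoxy)benzaldehyde; 8 (1S,2S,4aS,8aS)-2,5,5,8a-tetramethyldecahydronaphthalene-1-carbaldehyde
Product: 18 2-(allyloxy)-5-{hydroxy[(1S,2S,4aS,8aS)-2,5,5,8a-tetramethyldecahydronaphthalen-1-yl]methyl}-3,6-bis(methoxymethoxy)benzaldehyde (both C11 epimers), via amino alkoxide 16 (not isolated), via aryllithium 17 (not isolated)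
Conditions: MeNHCH2CH2NMe2, n-BuLi, THF, −20 °C; 15; n-BuLi, −78 °C; 8, −78 → −40 °C; H2O
Reagents that add atoms: none
Why: In situ protection of the aryl aldehyde as a lithium α-amino alkoxide, bromine–lithium exchange and 1,2-addition of the aryllithium (chelated by the ortho OMOM group) to the neopentyl-type aldehyde 8; the new C11 carbinol centre forms as a mixture that is lost in step 12, and water work-up returns the formyl group.

Step 12
Reactants: 18 2-(allyloxy)-5-{hydroxy[(1S,2S,4aS,8aS)-2,5,5,8a-tetramethyldecahydronaphthalen-1-yl]methyl}-3,6-bis(methoxymethoxy)benzaldehyde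
Product: 20 2-(allyloxy)-3,6-bis(methoxymethoxy)-5-{(E)-[(2S,4aS,8aS)-2,5,5,8a-tetramethyloctahydronaphthalen-1(2H)-ylidene]methyl}benzaldehyde, via benzylic mesylate 19 (not isolated)
Conditions: MsCl, Et3N, CH2Cl2, 0 °C → rt
Reagents that add atoms: none
Why: Dehydration by mesylation and E1 elimination, in which the electron-rich benzylic mesylate 19 ionises, the only β hydrogen (C9–H) is lost, and the alkene should form with the aryl group cis to C8 and away from the quaternary C10 (E), the geometry that avoids allylic strain.

Step 13
Reactants: 20 2-(allyloxy)-3,6-bis(methoxymethoxy)-5-{(E)-[(2S,4aS,8aS)-2,5,5,8a-tetramethyloctahydronaphthalen-1(2H)-ylidene]methyl}benzaldehyde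
Product: 21 2-(allyloxy)-3,6-dihydroxy-5-{(E)-[(2S,4aS,8aS)-2,5,5,8a-tetramethyloctahydronaphthalen-1(2H)-ylidene]methyl}benzaldehyde
Conditions: HCl (cat.), MeOH, 40 °C, argon
Reagents that add atoms: none
Why: Acid-catalysed solvolysis of the two MOM acetals in methanol, mild enough that the allyl ether, the aldehyde and the trisubstituted styrene should survive; the air-sensitive hydroquinone is kept under argon and used at once.

Step 14
Reactants: 21 2-(allyloxy)-3,6-dihydroxy-5-{(E)-[(2S,4aS,8aS)-2,5,5,8a-tetramethyloctahydronaphthalen-1(2H)-ylidene]methyl}benzaldehyde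
Product: 22 3-(allyloxy)-2-formyl-6-{(E)-[(2S,4aS,8aS)-2,5,5,8a-tetramethyloctahydronaphthalen-1(2H)-ylidene]methyl}-1,4-phenylene bis(hydrogen sulfate)
Conditions: SO3·pyridine (excess), pyridine, 50 °C; aq. NaHCO3
Reagents that add atoms: sulfur trioxide–pyridine complex, [O-]S(=O)(=O)[n+]1ccccc1
Why: O-sulfation of phenols with the sulfur trioxide–pyridine complex, where only the two hydroquinone hydroxyls (C2′ and C5′) are free and the C4′ oxygen is masked as the allyl ether, so the sulfation pattern is fixed by protection and not by selectivity.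

Step 15
Reactants: 22 3-(allyloxy)-2-formyl-6-{(E)-[(2S,4aS,8aS)-2,5,5,8a-tetramethyloctahydronaphthalen-1(2H)-ylidene]methyl}-1,4-phenylene bis(hydrogen sulfate)
Product: 23 2-formyl-3-hydroxy-6-{(E)-[(2S,4aS,8aS)-2,5,5,8a-tetramethyloctahydronaphthalen-1(2H)-ylidene]methyl}-1,4-phenylene bis(hydrogen sulfate) (target)
Conditions: Pd(PPh3)4 (5 mol %), K2CO3, MeOH, rt; Dowex 50W (H+ form), H2O, 0 °C
Reagents that add atoms: none
Why: Palladium-catalysed deallylation of the Tsuji–Trost type (π-allyl palladium formation from the aryl allyl ether and capture of the allyl unit by methanol), to which aryl sulfates, the aldehyde and the hindered styrene should be inert; proton exchange on the resin gives the free bis(hydrogen sulfate).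

Compound list
1 | methyl acetoacetate | COC(=O)CC(C)=O | starting material
2 | geranyl bromide, (2E)-1-bromo-3,7-dimethylocta-2,6-diene | CC(C)=CCC/C(C)=C/CBr | starting material
3 | sodium lithium dianion (dienolate) of methyl acetoacetate | C=C([O-])C=C([O-])OC.[Na+].[Li+] | intermediate
4 | methyl (6E)-7,11-dimethyl-3-oxododeca-6,10-dienoate | COC(=O)CC(=O)CC/C=C(\C)CCC=C(C)C | intermediate
5 | methyl (1R,4aS,8aS)-5,5,8a-trimethyl-2-oxodecahydronaphthalene-1-carboxylate (trans-decalin, C8 ketone, 9β-CO2Me) | O=C1CC[C@H]2C(C)(C)CCC[C@]2(C)[C@H]1C(=O)OC | intermediate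
6 | methyl (1S,4aS,8aS)-5,5,8a-trimethyl-2-methylidenedecahydronaphthalene-1-carboxylate | C=C1CC[C@H]2C(C)(C)CCC[C@]2(C)[C@H]1C(=O)OC | intermediate
7 | methyl (1S,2S,4aS,8aS)-2,5,5,8a-tetramethyldecahydronaphthalene-1-carboxylate (8β-methyl) | C[C@H]1CC[C@H]2C(C)(C)CCC[C@]2(C)[C@H]1C(=O)OC | intermediate
8 | (1S,2S,4aS,8aS)-2,5,5,8a-tetramethyldecahydronaphthalene-1-carbaldehyde | C[C@H]1CC[C@H]2C(C)(C)CCC[C@]2(C)[C@H]1C=O | intermediate
9 | 2,5-dihydroxybenzaldehyde | O=Cc1cc(O)ccc1O | starting material
10 | 2,5-bis(methoxymethoxy)benzaldehyde | O=Cc1cc(OCOC)ccc1OCOC | intermediate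
11 | 2,5-bis(methoxymethoxy)phenyl formate | O=COc1cc(OCOC)ccc1OCOC | intermediate
12 | 2,5-bis(methoxymethoxy)phenol | Oc1cc(OCOC)ccc1OCOC | intermediate
13 | 2-hydroxy-3,6-bis(methoxymethoxy)benzaldehyde | O=Cc1c(O)c(OCOC)ccc1OCOC | intermediate
14 | 5-bromo-2-hydroxy-3,6-bis(methoxymethoxy)benzaldehyde | O=Cc1c(O)c(OCOC)cc(Br)c1OCOC | intermediate
15 | 2-(allyloxy)-5-bromo-3,6-bis(methoxymethoxy)benzaldehyde | O=Cc1c(OCC=C)c(OCOC)cc(Br)c1OCOC | intermediate
16 | lithium α-amino alkoxide of 15 (adduct with lithium N,N,N′-trimethylethylenediamide) | [Li]OC(N(C)CCN(C)C)c1c(OCC=C)c(OCOC)cc(Br)c1OCOC | intermediate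
17 | 5-lithio derivative of 16 (aryllithium) | [Li]OC(N(C)CCN(C)C)c1c(OCC=C)c(OCOC)cc([Li])c1OCOC | intermediate
18 | 2-(allyloxy)-5-{hydroxy[(1S,2S,4aS,8aS)-2,5,5,8a-tetramethyldecahydronaphthalen-1-yl]methyl}-3,6-bis(methoxymethoxy)benzaldehyde (C11 epimers) | C[C@H]1CC[C@H]2C(C)(C)CCC[C@]2(C)[C@H]1C(O)c1cc(OCOC)c(OCC=C)c(C=O)c1OCOC | intermediate
19 | methanesulfonate of 18 | C[C@H]1CC[C@H]2C(C)(C)CCC[C@]2(C)[C@H]1C(OS(C)(=O)=O)c1cc(OCOC)c(OCC=C)c(C=O)c1OCOC | intermediate
20 | 2-(allyloxy)-3,6-bis(methoxymethoxy)-5-{(E)-[(2S,4aS,8aS)-2,5,5,8a-tetramethyloctahydronaphthalen-1(2H)-ylidene]methyl}benzaldehyde | C[C@H]1CC[C@H]2C(C)(C)CCC[C@]2(C)/C1=C/c1cc(OCOC)c(OCC=C)c(C=O)c1OCOC | intermediate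
21 | 2-(allyloxy)-3,6-dihydroxy-5-{(E)-[(2S,4aS,8aS)-2,5,5,8a-tetramethyloctahydronaphthalen-1(2H)-ylidene]methyl}benzaldehyde | C[C@H]1CC[C@H]2C(C)(C)CCC[C@]2(C)/C1=C/c1cc(O)c(OCC=C)c(C=O)c1O | intermediate
22 | 3-(allyloxy)-2-formyl-6-{(E)-[(2S,4aS,8aS)-2,5,5,8a-tetramethyloctahydronaphthalen-1(2H)-ylidene]methyl}-1,4-phenylene bis(hydrogen sulfate) | C[C@H]1CC[C@H]2C(C)(C)CCC[C@]2(C)/C1=C/c1cc(OS(=O)(=O)O)c(OCC=C)c(C=O)c1OS(=O)(=O)O | intermediate
23 | 2-formyl-3-hydroxy-6-{(E)-[(2S,4aS,8aS)-2,5,5,8a-tetramethyloctahydronaphthalen-1(2H)-ylidene]methyl}-1,4-phenylene bis(hydrogen sulfate) | C[C@H]1CC[C@H]2C(C)(C)CCC[C@]2(C)/C1=C/c1cc(OS(=O)(=O)O)c(O)c(C=O)c1OS(=O)(=O)O | target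

Total step count: 15.
Longest linear sequence: 10 steps (steps 1–5 followed by steps 11–15; the arene branch, steps 6–10 followed by 11–15, is equally long).

Steps most likely to fail

Step 2 (Proposed new method). What may go wrong is insufficient facial discrimination by the catalyst in the first ring closure, or diversion of the cascade to monocyclic or O-cyclised material. The fallback uses known chemistry and sets out from 4: SnCl4 in CH2Cl2 (0 °C → rt) brings about the established racemic bicyclization of this class of polyene β-keto esters, forming the same C4–C5 and C9–C10 bonds. The racemate, that is 5 together with its mirror image, the ent-keto ester F1, is separated by preparative chromatography on a chiral stationary phase; 5 comes back to the route at step 3 and F1 is set aside.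

Step 11. What may go wrong is incomplete masking of the formyl group in the flask, so that butyllithium or the aryllithium adds to it, or enolisation of the hindered aldehyde 8 by the basic aryllithium. The fallback sets out from 15, which is protected as the dimethyl acetal F2 (HC(OMe)3, pyridinium tosylate, MeOH). Bromine–lithium exchange (n-BuLi, THF, −78 °C) gives the aryllithium F3, which is transmetalated with anhydrous CeCl3 to the less basic arylcerium dichloride F4. Its addition to 8 gives the carbinol acetal F5, whose acetal is hydrolysed during a dilute citric acid work-up, so the route is rejoined at 18.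

Step 4. What may go wrong is poor facial selectivity (hydrogen delivered from the β face gives the equatorial C8 epimer) or migration of the exocyclic double bond into the ring on the catalyst before reduction. The fallback sets out from 6: hydroboration with 9-BBN (THF, rt → 60 °C), a much bulkier reagent that should approach only from the α face and place hydrogen on C8 and boron on C12, gives the alkylborane F6. Base-induced iodinolysis (I2, NaOMe, MeOH) converts the primary C–B bond into the primary iodide F7, and radical reduction (Bu3SnH, AIBN, toluene, 80 °C) gives 7, where the route is rejoined.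

Further compounds
F1 | step 2 | methyl (1S,4aR,8aR)-5,5,8a-trimethyl-2-oxodecahydronaphthalene-1-carboxylate (enantiomer of 5) | O=C1CC[C@@H]2C(C)(C)CCC[C@@]2(C)[C@@H]1C(=O)OC
F2 | step 11 | 2-(allyloxy)-5-bromo-1-(dimethoxymethyl)-3,6-bis(methoxymethoxy)benzene (numbered as in 15) | COC(OC)c1c(OCC=C)c(OCOC)cc(Br)c1OCOC
F3 | step 11 | aryllithium from F2 | COC(OC)c1c(OCC=C)c(OCOC)cc([Li])c1OCOC
F4 | step 11 | arylcerium dichloride from F3 | COC(OC)c1c(OCC=C)c(OCOC)cc([Ce](Cl)Cl)c1OCOC
F5 | step 11 | dimethyl acetal of 18 (C11 epimers) | C[C@H]1CC[C@H]2C(C)(C)CCC[C@]2(C)[C@H]1C(O)c1cc(OCOC)c(OCC=C)c(C(OC)OC)c1OCOC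
F6 | step 4 | methyl (1S,4aS,8aS)-2β-[(9-borabicyclo[3.3.1]nonan-9-yl)methyl]-5,5,8a-trimethyldecahydronaphthalene-1-carboxylate | C1CCC2CCCC1B2C[C@H]3CC[C@H]4C(C)(C)CCC[C@]4(C)[C@H]3C(=O)OC
F7 | step 4 | methyl (1S,4aS,8aS)-2β-(iodomethyl)-5,5,8a-trimethyldecahydronaphthalene-1-carboxylate | IC[C@H]1CC[C@H]2C(C)(C)CCC[C@]2(C)[C@H]1C(=O)OC
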